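Amounts came first. In the west run, c(target) stood at 0.0466 M at 58 h from 0.120 M of starting material charged, and the last interval added 0.00140 M. I had to decide whether the next flask, the north run, should be read beyond 58 h.

| flask | starting material | free catalyst | time |
|---|---|---|---|
| west | 0.120 M | 0.0120 M |  |
| north-east | 0.0480 M | 0.0120 M |  |
| north-west | 0.120 M | 0.0180 M |  |
| north | 0.0300 M | 0.0120 M | 58 h |

- west run (time / h: [target] / M): 12: 0.0240; 23: 0.0358; 35: 0.0431; 46: 0.0452; 58: 0.0466
- north-east run (time / h: [target] / M): 12: 0.0134; 23: 0.0191; 35: 0.0210; 46: 0.0228; 58: 0.0233
- north-west run (time / h: [target] / M): 12: 0.0494; 23: 0.0662; 35: 0.0718; 46: 0.0733; 58: 0.0744

(scatter of a reading: 4 × 10⁻⁴ M)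

- Overall: starting material -> target, with free catalyst as catalyst.
- Constant volume, constant temperature.
- What is held in complexes is read along with the free species.
- An order is taken over about fifteen percent of the charge, up and down.

- the power of [free catalyst] that the first rate follows, about the charge of the west run; measure it at two percent of starting material made into target
- the power of [starting material] that the first rate follows, about the charge of the west run; measure it at two percent of starting material made into target (one fixed amount of target, the same in the runs compared)
- target in the north run at 58 h, as a share of the starting material charged

For the north run I leaned on the north-east run, which has the same c(free catalyst) and a c(starting material) nearer to the north run's than the west run's is. It gave a stall half-time of 9.72 h. By stall half-time I mean the time in which a run makes half of its last reading, worked out from its first and last readings as if the part still to come fell like a pseudo-first-order decay.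

The last readings were 38.8% of the charge in the west run and 48.5% in the north-east run. Taking the power of the charge that joins these two shares and carrying it down to the north run, I reckoned a share of 54.4%, or 0.0163 M of target. At 58 h, the part still to come would be 1.60% of that, 2.61 × 10⁻⁴ M, which is less than the scatter of 4 × 10⁻⁴ M. So I kept the recipe and planned no later reading.

The forecast gave 2 and 0.5 for the two orders and 52% for the north run, reasoning that “the stall depends on catalyst, so the catalyst is dying”. My share stood 2.4 percentage points above its figure.

The north run gave 50.2% of its charge as target at 58 h. About the charge of the west run, the order came to 2.1 in free catalyst and 0.44 in starting material. The scheme behind the runs was this: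

    free catalyst + starting material ⇌ catalyst-substrate complex, settled at all times (3.610 /M)
    catalyst-substrate complex + free catalyst → target + 2 free catalyst (90.72 /M/h)
    catalyst-substrate complex → spent catalyst + starting material (0.04212 /h)
    starting material → decomposed substrate (0.03924 /h)

A power law fitted to the runs left a root mean square residual of 22 in units of the scatter. The north run's share is 0.0150 M of target, and the same reckoned fraction of that comes to 2.40 × 10⁻⁴ M, again less than the scatter. The north-west run's readings give a stall half-time of 7.63 h, which puts target at half of that run's charge at 18.1 h, and the north-west run reached it at 17.5 h.

(The runs are calculated from invented constants; noise was put on by code.)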